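**Retrosynthetic overview**
1. Target 16 ⇐ hexabenzyl ether 15 by global hydrogenolysis.
2. The oxolane ring of 15 ⇐ Lewis-acid ring expansion of aroylcyclopropane 14 with aldehyde 8 (formal (3+2), stepwise and ionic; forms C2–C3 and C5–O, breaks one cyclopropane C–C bond).
3. Cyclopropane 14 ⇐ enantioselective carbene transfer from diazoketone 13 to (E)-alkene 11; this sets the only centre that cannot equilibrate later (C4).
4. 11 ⇐ chalcone 9 (reductive 1,3-transposition) ⇐ ketone 4 + aldehyde 8; 13 ⇐ 4; 4 ⇐ resorcinol + acetic acid; 8 ⇐ 4-bromophenol + DMF.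
5. Ring order: cyclopropane first, then the oxolane by expansion of it.

Assumption: the SMILES is read as the all-trans (2S,3S,4S,5S) oxolane, numbered O1, C2 (4-hydroxyphenyl), C3 (aroyl), C4 (4-hydroxybenzyl), C5 (2,4-dihydroxyphenyl).

**Route**

Step 1
Reactants: 1 resorcinol; 2 acetic acid
Product: 3 1-(2,4-dihydroxyphenyl)ethan-1-one
Conditions: ZnCl2, AcOH (neat), 140 °C
Reagents that add atoms: none
Why: Nencki reaction (ZnCl2-mediated Friedel–Crafts C-acylation) at C4 of resorcinol, para to one hydroxyl and ortho to the other; no stereocentre.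

Step 2
Reactants: 3 1-(2,4-dihydroxyphenyl)ethan-1-one
Product: 4 1-[2,4-bis(benzyloxy)phenyl]ethan-1-one
Conditions: BnBr (2.5 equiv), K2CO3, DMF, 80 °C
Reagents that add atoms: benzyl bromide BrCc1ccccc1
Why: Williamson ether synthesis; heating in DMF also alkylates the hydrogen-bonded 2-hydroxyl.

Step 3
Reactants: 5 4-bromophenol
Product: 6 1-(benzyloxy)-4-bromobenzene
Conditions: BnBr, K2CO3, acetone, reflux
Reagents that add atoms: benzyl bromide BrCc1ccccc1
Why: Williamson ether synthesis on a simple phenol.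

Step 4
Reactants: 6 1-(benzyloxy)-4-bromobenzene
Product: 8 4-(benzyloxy)benzaldehyde, via 4-(benzyloxy)phenyllithium 7 (not isolated)
Conditions: n-BuLi, THF, −78 °C; DMF, −78 → 0 °C; H2O
Reagents that add atoms: N,N-dimethylformamide CN(C)C=O
Why: bromine–lithium exchange followed by Bouveault formylation of the aryllithium.

Step 5
Reactants: 4 1-[2,4-bis(benzyloxy)phenyl]ethan-1-one; 8 4-(benzyloxy)benzaldehyde
Product: 9 (E)-1-[2,4-bis(benzyloxy)phenyl]-3-[4-(benzyloxy)phenyl]prop-2-en-1-one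
Conditions: KOH, EtOH, 25 °C
Reagents that add atoms: none
Why: Claisen–Schmidt aldol condensation; E1cB dehydration gives the (E)-enone.

Step 6
Reactants: 9 (E)-1-[2,4-bis(benzyloxy)phenyl]-3-[4-(benzyloxy)phenyl]prop-2-en-1-one
Product: 11 2,4-bis(benzyloxy)-1-{(1E)-3-[4-(benzyloxy)phenyl]prop-1-en-1-yl}benzene, via chalcone tosylhydrazone 10 (not isolated)
Conditions: TsNHNH2, EtOH, 60 °C; evaporate; catecholborane, CHCl3, 0 °C; NaOAc·3H2O, reflux
Reagents that add atoms: none
Why: reductive 1,3-transposition of an enone tosylhydrazone: hydride adds to C=N, sulfinate is lost, and the allylic diazene expels N2 by a retro-ene shift that moves the double bond next to the 2,4-dialkoxyphenyl ring with (E) geometry.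

Step 7
Reactants: 4 1-[2,4-bis(benzyloxy)phenyl]ethan-1-one
Product: 13 1-[2,4-bis(benzyloxy)phenyl]-2-diazoethan-1-one, via trifluoroacetylated ketone 12 (not isolated)
Conditions: LiN(SiMe3)2, THF, −78 °C; CF3CO2CH2CF3; then MsN3, Et3N, H2O, MeCN, 25 °C
Reagents that add atoms: methanesulfonyl azide CS(=O)(=O)N=[N+]=[N-]
Why: detrifluoroacetylative (Regitz-type) diazo transfer; Claisen trifluoroacetylation activates the methyl ketone and the triazoline from MsN3 fragments with loss of the trifluoroacetyl group.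

Step 8
Reactants: 11 2,4-bis(benzyloxy)-1-{(1E)-3-[4-(benzyloxy)phenyl]prop-1-en-1-yl}benzene; 13 1-[2,4-bis(benzyloxy)phenyl]-2-diazoethan-1-one
Product: 14 {(1R,2R,3R)-2-[4-(benzyloxy)benzyl]-3-[2,4-bis(benzyloxy)phenyl]cyclopropyl}[2,4-bis(benzyloxy)phenyl]methanone
Conditions: [Co(3,5-DitBu-ChenPhyrin)] (5 mol %), 13 (1.5 equiv, in portions), toluene, 40 °C
Reagents that add atoms: none
Why: Proposed new method: a divalent cobalt complex of a D2-symmetric chiral amidoporphyrin turns 13 into an alpha-cobalt alkyl radical (trivalent cobalt) held by N–H···O=C hydrogen bonds, which adds face-selectively to the non-benzylic alkene carbon of 11 (this alone fixes the benzyl-bearing centre, later C4) and then closes by 3-exo-tet radical substitution at the Co–C bond; this stepwise radical path should tolerate the 1,2-disubstituted alkene and avoid the oxonium-ylide [1,2]-shift that an electrophilic rhodium or copper carbene would undergo with the ortho benzyloxy group; the closest known reaction type is cobalt-porphyrin metalloradical asymmetric cyclopropanation of terminal styrenes with acceptor-substituted diazo compounds, not yet shown for an internal (E)-beta-alkylstyrene with an aryl diazomethyl ketone, and the catalyst antipode that gives the (2R) centre is fixed in a first screen.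

Step 9
Reactants: 14 {(1R,2R,3R)-2-[4-(benzyloxy)benzyl]-3-[2,4-bis(benzyloxy)phenyl]cyclopropyl}[2,4-bis(benzyloxy)phenyl]methanone; 8 4-(benzyloxy)benzaldehyde
Product: 15 [2,4-bis(benzyloxy)phenyl]{(2S,3S,4S,5S)-4-[4-(benzyloxy)benzyl]-5-[2,4-bis(benzyloxy)phenyl]-2-[4-(benzyloxy)phenyl]oxolan-3-yl}methanone
Conditions: Sc(OTf)3 (10 mol %), 4 Å MS, CH2Cl2, 0 → 25 °C
Reagents that add atoms: none
Why: Lewis-acid-catalysed ring expansion of a donor–acceptor cyclopropane with an aldehyde (formal (3+2), stepwise and ionic): Sc(OTf)3 chelated by the ketone and its ortho benzyloxy oxygen breaks the C1–C3 cyclopropane bond to a 2,4-dialkoxybenzyl cation and a scandium enolate, the aldehyde oxygen adds to the cation, the enolate closes onto the resulting oxocarbenium ion, and since both bond formations are reversible under the Lewis acid, C2, C3 and C5 settle trans to their neighbours around the untouched benzyl-bearing centre C4, giving the all-trans (2S,3S,4S,5S) oxolane.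

Step 10
Reactants: 15 [2,4-bis(benzyloxy)phenyl]{(2S,3S,4S,5S)-4-[4-(benzyloxy)benzyl]-5-[2,4-bis(benzyloxy)phenyl]-2-[4-(benzyloxy)phenyl]oxolan-3-yl}methanone
Product: 16 (2,4-dihydroxyphenyl)[(2S,3S,4S,5S)-5-(2,4-dihydroxyphenyl)-4-(4-hydroxybenzyl)-2-(4-hydroxyphenyl)oxolan-3-yl]methanone
Conditions: H2 (1 atm), Pd/C, EtOAc/MeOH, 25 °C
Reagents that add atoms: none
Why: catalytic hydrogenolysis of six aryl benzyl ethers, which cleave faster than the dialkyl benzylic C–O bonds of the oxolane or the electron-rich, chelated aryl ketone; neutral conditions leave all four stereocentres untouched.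

**Compound list**

1 | resorcinol | Oc1cccc(O)c1 | starting material
2 | acetic acid | CC(=O)O | starting material
3 | 1-(2,4-dihydroxyphenyl)ethan-1-one | CC(=O)c1ccc(O)cc1O | intermediate
4 | 1-[2,4-bis(benzyloxy)phenyl]ethan-1-one | CC(=O)c1ccc(OCc2ccccc2)cc1OCc1ccccc1 | intermediate
5 | 4-bromophenol | Oc1ccc(Br)cc1 | starting material
6 | 1-(benzyloxy)-4-bromobenzene | Brc1ccc(OCc2ccccc2)cc1 | intermediate
7 | 4-(benzyloxy)phenyllithium | [Li]c1ccc(OCc2ccccc2)cc1 | intermediate (not isolated)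
8 | 4-(benzyloxy)benzaldehyde | O=Cc1ccc(OCc2ccccc2)cc1 | intermediate
9 | (E)-1-[2,4-bis(benzyloxy)phenyl]-3-[4-(benzyloxy)phenyl]prop-2-en-1-one | O=C(/C=C/c1ccc(OCc2ccccc2)cc1)c1ccc(OCc2ccccc2)cc1OCc1ccccc1 | intermediate
10 | N'-{(2E)-1-[2,4-bis(benzyloxy)phenyl]-3-[4-(benzyloxy)phenyl]prop-2-en-1-ylidene}-4-methylbenzenesulfonohydrazide | Cc1ccc(cc1)S(=O)(=O)NN=C(/C=C/c1ccc(OCc2ccccc2)cc1)c1ccc(OCc2ccccc2)cc1OCc1ccccc1 | intermediate (not isolated)
11 | 2,4-bis(benzyloxy)-1-{(1E)-3-[4-(benzyloxy)phenyl]prop-1-en-1-yl}benzene | c1ccccc1COc1ccc(/C=C/Cc2ccc(OCc3ccccc3)cc2)c(OCc2ccccc2)c1 | intermediate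
12 | 1-[2,4-bis(benzyloxy)phenyl]-4,4,4-trifluorobutane-1,3-dione (present as its lithium enolate) | O=C(CC(=O)C(F)(F)F)c1ccc(OCc2ccccc2)cc1OCc1ccccc1 | intermediate (not isolated)
13 | 1-[2,4-bis(benzyloxy)phenyl]-2-diazoethan-1-one | [N-]=[N+]=CC(=O)c1ccc(OCc2ccccc2)cc1OCc1ccccc1 | intermediate
14 | {(1R,2R,3R)-2-[4-(benzyloxy)benzyl]-3-[2,4-bis(benzyloxy)phenyl]cyclopropyl}[2,4-bis(benzyloxy)phenyl]methanone (benzyl trans to aryl, aroyl trans to aryl) | O=C(c1ccc(OCc2ccccc2)cc1OCc1ccccc1)[C@@H]1[C@H](Cc2ccc(OCc3ccccc3)cc2)[C@H]1c1ccc(OCc2ccccc2)cc1OCc1ccccc1 | intermediate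
15 | [2,4-bis(benzyloxy)phenyl]{(2S,3S,4S,5S)-4-[4-(benzyloxy)benzyl]-5-[2,4-bis(benzyloxy)phenyl]-2-[4-(benzyloxy)phenyl]oxolan-3-yl}methanone | O=C(c1ccc(OCc2ccccc2)cc1OCc1ccccc1)[C@H]1[C@H](Cc2ccc(OCc3ccccc3)cc2)[C@@H](c2ccc(OCc3ccccc3)cc2OCc2ccccc2)O[C@@H]1c1ccc(OCc2ccccc2)cc1 | intermediate
16 | (2,4-dihydroxyphenyl)[(2S,3S,4S,5S)-5-(2,4-dihydroxyphenyl)-4-(4-hydroxybenzyl)-2-(4-hydroxyphenyl)oxolan-3-yl]methanone | O=C(c1ccc(O)cc1O)[C@H]1[C@H](Cc2ccc(O)cc2)[C@@H](c2ccc(O)cc2O)O[C@@H]1c1ccc(O)cc1 | target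

**Step count and risks**

Total step count: 10. Longest linear sequence: 7 steps (1, 2, 5, 6, 8, 9, 10; the branch 3, 4, 5, 6, 8, 9, 10 is equally long).

The three steps most likely to fail:

Step 6. The tosylhydrazone of this hindered, electron-rich chalcone may close to an N-tosylpyrazoline or be reduced slowly. The fallback sets out from 9 and comes back at 11. Both the alkene and the ketone of 9 are reduced with NaBH4 and NiCl2·6H2O in MeOH/THF (benzyl ethers survive) to the saturated alcohol 1-[2,4-bis(benzyloxy)phenyl]-3-[4-(benzyloxy)phenyl]propan-1-ol F1. Catalytic TsOH in toluene at 50 °C then dehydrates F1 through the 2,4-dialkoxybenzyl cation (E1) to the conjugated (E)-alkene 11.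

Step 8 (the proposed new step). The internal alkene may react too slowly, the carbene radical may abstract a benzylic hydrogen, or the enantioselectivity may be low. The fallback uses known chemistry, sets out from 11 and 4 and comes back at 14.
- Shi epoxidation of 11 (KHSO5, K2CO3 buffer, MeCN/dimethoxymethane, 0 °C, with the ketone antipode derived from L-fructose) gives (2S,3S)-2-[4-(benzyloxy)benzyl]-3-[2,4-bis(benzyloxy)phenyl]oxirane F2, kept base-washed because it is acid-labile.
- Ketone 4 is brominated with CuBr2 in refluxing EtOAc to 2-bromo-1-[2,4-bis(benzyloxy)phenyl]ethan-1-one F3.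
- Michaelis–Arbuzov reaction of F3 with P(OEt)3 at 120 °C gives diethyl {2-[2,4-bis(benzyloxy)phenyl]-2-oxoethyl}phosphonate F4.
- The sodium salt of F4 (NaH, DME, 85 °C) opens F2 and closes the three-membered ring in a Wadsworth–Emmons cyclopropanation, with inversion at both epoxide carbons, to give 14. A C1 epimer would converge in step 9.

Step 9. The cyclopropyl ketone may isomerise to a 2,3-dihydrofuran (Cloke–Wilson), the cation may lose the C4 proton, or the 2,5-cis adduct may not equilibrate fully. The fallback sets out from 14 and comes back at 15.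
- Acid-catalysed methanolysis of the donor–acceptor cyclopropane (TsOH cat., MeOH/CH2Cl2, 25 °C) gives (3S)-1,4-bis[2,4-bis(benzyloxy)phenyl]-3-[4-(benzyloxy)benzyl]-4-methoxybutan-1-one F5 as a mixture at the methoxy carbon. Its only enolisable position is the CH2 next to the ketone.
- Aldol addition of the enolate of F5 (LiN(i-Pr)2, THF, −78 °C) to 8 gives (3S)-1,4-bis[2,4-bis(benzyloxy)phenyl]-3-[4-(benzyloxy)benzyl]-2-{[4-(benzyloxy)phenyl](hydroxy)methyl}-4-methoxybutan-1-one F6.
- BF3·OEt2 (cat., CH2Cl2, 0 °C) ionises the benzylic methyl ether of F6 and the hydroxyl captures the cation (SN1 cycloetherification under thermodynamic control) to give all-trans 15.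

**Further compounds**

F1 | step 6 | 1-[2,4-bis(benzyloxy)phenyl]-3-[4-(benzyloxy)phenyl]propan-1-ol (racemic) | OC(CCc1ccc(OCc2ccccc2)cc1)c1ccc(OCc2ccccc2)cc1OCc1ccccc1
F2 | step 8 | (2S,3S)-2-[4-(benzyloxy)benzyl]-3-[2,4-bis(benzyloxy)phenyl]oxirane | O1[C@@H](Cc2ccc(OCc3ccccc3)cc2)[C@@H]1c1ccc(OCc2ccccc2)cc1OCc1ccccc1
F3 | step 8 | 2-bromo-1-[2,4-bis(benzyloxy)phenyl]ethan-1-one | BrCC(=O)c1ccc(OCc2ccccc2)cc1OCc1ccccc1
F4 | step 8 | diethyl {2-[2,4-bis(benzyloxy)phenyl]-2-oxoethyl}phosphonate | CCOP(=O)(CC(=O)c1ccc(OCc2ccccc2)cc1OCc1ccccc1)OCC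
F5 | step 9 | (3S)-1,4-bis[2,4-bis(benzyloxy)phenyl]-3-[4-(benzyloxy)benzyl]-4-methoxybutan-1-one | O=C(C[C@H](Cc1ccc(OCc2ccccc2)cc1)C(OC)c1ccc(OCc2ccccc2)cc1OCc1ccccc1)c1ccc(OCc2ccccc2)cc1OCc1ccccc1
F6 | step 9 | (3S)-1,4-bis[2,4-bis(benzyloxy)phenyl]-3-[4-(benzyloxy)benzyl]-2-{[4-(benzyloxy)phenyl](hydroxy)methyl}-4-methoxybutan-1-one | O=C(C(C(O)c1ccc(OCc2ccccc2)cc1)[C@H](Cc1ccc(OCc2ccccc2)cc1)C(OC)c1ccc(OCc2ccccc2)cc1OCc1ccccc1)c1ccc(OCc2ccccc2)cc1OCc1ccccc1
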